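Minutes, not rate constants, were what I wanted on the board: how long each stage of the flask takes at its charged amounts.

| setting | elm | ash | birch | flask |
|---|---|---|---|---|
| substrate | 0.56 M | 0.56 M | 0.56 M | 0.56 M |
| reagent | 0.39 M | 0.88 M | 0.588 M | 0.588 M |
| free catalyst | 0.56 mM | 0.56 mM | 1.1 mM | 0.56 mM |
| remark | run made earlier | run made earlier | run made earlier |  |
| time |  |  |  | 20 min |

| run | time / min | target / % | substrate / % | open intermediate / % |
|---|---|---|---|---|
| elm | 1.33 | 0.4 | 98.8 | 2.2 |
| elm | 4.00 | 1.3 | 96.3 | 3.2 |
| elm | 6.00 | 0.7 | 94.0 | 3.9 |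
| elm | 10.0 | 3.1 | 90.7 | 5.4 |
| elm | 15.0 | 5.9 | 87.3 | 6.2 |
| elm | 20.0 | 8.4 | 84.0 | 7.3 |
| elm | 25.0 | 10.5 | 80.7 | 7.4 |
| ash | 1.33 | 0.8 | 98.5 | 1.3 |
| ash | 4.00 | 0.5 | 95.9 | 4.2 |
| ash | 6.00 | 1.2 | 94.5 | 4.8 |
| ash | 10.0 | 3.4 | 90.5 | 5.8 |
| ash | 15.0 | 6.2 | 85.9 | 6.6 |
| ash | 20.0 | 9.1 | 82.9 | 7.5 |
| ash | 25.0 | 11.6 | 79.7 | 6.8 |
| birch | 2.00 | 0.7 | 95.8 | 3.9 |
| birch | 6.00 | 4.8 | 89.0 | 5.9 |
| birch | 12.0 | 11.0 | 81.1 | 7.4 |
| birch | 15.0 | 13.7 | 76.1 | 6.7 |
| birch | 25.0 | 23.4 | 65.2 | 6.2 |

(each reading ± 0.5 percentage points)

- a species is counted by the substrate in it: one side product counts as two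
- what may be going on: substrate + free catalyst <-> free catalyst + open intermediate; free catalyst + open intermediate <-> catalyst intermediate; reagent + catalyst intermediate -> free catalyst + target; substrate + free catalyst -> spent catalyst; substrate + target -> side product

- target present at 20 min, in percent of the substrate charged
- substrate present at 20 min, in percent of the substrate charged
- open intermediate present at 20 min, in percent of the substrate charged

The fastest rung I could only bound. The catalyst charge was 0.100% of the substrate, against a scatter of 0.5 percentage points. Going from elm to ash multiplied the reagent by 2.26, while target at 25.0 min moved from 10.5% to 11.6%, a smaller factor, so I put the reagent's step below the minutes.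

From 15.0 min to 25.0 min open intermediate stood near 6.97% in elm and ash, while target rose 4.6 points and 5.4 points. That made the pool's passing time 13.9 min, or as a half-life 9.66 min: the draining half-life, the time the standing open intermediate takes to pass half of itself on to target. Birch, with 1.96 times the catalyst, read 4.61 min, so the elm and ash value was twice the birch one.

The slowest rung was substrate: elm's readings gave a half-life of 80.8 min, longer than the asked 20 min. For the flask I therefore committed to open intermediate near 6.97%, substrate near 83.5%, and, draining the pool from 10.0 min onward, target 7.92%.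

The forecast said 8.7% target, 83.5% substrate and 7.1% open intermediate, holding that “the reagent is nearly zero order”. The flask gave 8.40%, 83.2% and 6.91%.

    substrate + free catalyst ⇌ free catalyst + open intermediate (K = 0.341, k = 0.352 M⁻¹ s⁻¹)
    free catalyst + open intermediate ⇌ catalyst intermediate (K = 150 M⁻¹, k = 3.13 M⁻¹ s⁻¹)
    reagent + catalyst intermediate → free catalyst + target (k = 1.91 M⁻¹ s⁻¹)
    substrate + free catalyst → spent catalyst (k = 1.47 × 10⁻⁴ M⁻¹ s⁻¹)
    substrate + target → side product (k = 3.53 × 10⁻⁴ M⁻¹ s⁻¹)

In this flask the forward opening step alone gave substrate a half-life of 66 min at 8.42 min, long against 20 min, while open intermediate's forward loss to catalyst intermediate had a half-life of 8.0 min at 20.0 min, against 0.63 s at 8.42 min for catalyst intermediate meeting reagent. My draining half-life stood at 9.66 min. Carried to the neighbour reading of this flask at 5.0 min, with pools of 4.02% there and 5.82% at 10.0 min, it gives a target gain of 1.8 points; the flask gained 2.2 points.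

The numbers in the tables come from a simulation on assumed constants, noise included.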